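**Retrosynthetic overview**
1. The methylene bridge is cut last: ring B (from phloroglucinol) is carried as its Mannich base 27, whose ortho-quinone methide is trapped by C6 of the ring-A triketone 22.
2. Ring A is a cross-conjugated cyclohexa-2,5-dien-1-one: its quaternary C4 (methyl, prenyl) lies para to the C1 ketone, and the C2=C3 unit between them (hexanoyl on C2, oxygen on C3) has the oxidation level of a β-alkoxy ynone. Cutting C1–C2 and C3–C4 gives ynone 18 and the strained cyclobutenone 13, in which C4 is bonded directly to C1.
3. Forward, nickel opens that C1–C4 bond and stitches the alkyne in (strain release, formal [4+2]). C4 cannot aromatise and keeps its configuration, so ring A arrives with all its carbons, its three ring oxygens and the stereocentre in one operation.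
4. The stereocentre is set earlier on the four-membered ring: ketene/ethoxyacetylene [2+2], hydrolysis to the achiral cyclobutane-1,3-dione, catalytic desymmetrisation, then nitrogen-to-oxygen exchange.
5. Ring order: cyclobutenone (step 3), then ring A (step 9); ring B is bought as phloroglucinol.

Key step: step 9

Assumption: ring A is an enolised cyclic β-triketone, so the drawn tautomer stands for all of them; by the CIP rules its quaternary carbon is (R).

**Route**

Step 1
Reactants: 1 propionic acid; 2 prenyl bromide (1-bromo-3-methylbut-2-ene)
Product: 4 2,5-dimethylhex-4-enoic acid (racemic), via dilithium enediolate 3 (not isolated)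
Conditions: LiN(iPr)2 (2.1 equiv), THF, 0 °C; then 2, 0 °C → rt; aq. HCl
Reagents that add atoms: none
Why: α-Alkylation of a carboxylic acid dianion (enediolate alkylation) at the primary carbon of the allylic bromide; the stereocentre formed is irrelevant because it becomes the ketene carbon in step 3.

Step 2
Reactants: 4 2,5-dimethylhex-4-enoic acid
Product: 5 2,5-dimethylhex-4-enoyl chloride (racemic)
Conditions: (COCl)2 (1.2 equiv), DMF (cat.), CH2Cl2, 0 °C → rt
Reagents that add atoms: oxalyl chloride, O=C(Cl)C(=O)Cl
Why: Acid chloride formation through the catalytic chloroiminium species, cold and short enough to spare the trisubstituted alkene.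

Step 3
Reactants: 5 2,5-dimethylhex-4-enoyl chloride; 6 ethoxyacetylene
Product: 8 rac-3-ethoxy-4-methyl-4-(3-methylbut-2-en-1-yl)cyclobut-2-en-1-one, via methyl(prenyl)ketene 7 (not isolated)
Conditions: 6 (2 equiv), Et3N (1.3 equiv), Et2O, 0 °C → rt
Reagents that add atoms: none
Why: Dehydrochlorination gives the disubstituted ketene, which undergoes the known thermal ketene–ynol ether [2+2] cycloaddition (ketene carbonyl carbon to the nucleophilic CH terminus of the alkyne) to give the 3-alkoxycyclobutenone; the quaternary centre forms racemic here.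

Step 4
Reactants: 8 rac-3-ethoxy-4-methyl-4-(3-methylbut-2-en-1-yl)cyclobut-2-en-1-one
Product: 9 2-methyl-2-(3-methylbut-2-en-1-yl)cyclobutane-1,3-dione
Conditions: 1 M aq. HCl, THF, 0 °C → rt
Reagents that add atoms: water, O
Why: Acid hydrolysis of the vinylogous ester makes the two carbonyl carbons equivalent and gives the achiral 2,2-disubstituted cyclobutane-1,3-dione, the substrate for desymmetrisation.

Step 5
Reactants: 9 2-methyl-2-(3-methylbut-2-en-1-yl)cyclobutane-1,3-dione; 10 aniline
Product: 11 (S)-4-methyl-4-(3-methylbut-2-en-1-yl)-3-(phenylamino)cyclobut-2-en-1-one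
Conditions: TRIP [3,3′-bis(2,4,6-triisopropylphenyl)-1,1′-binaphthyl-2,2′-diyl hydrogen phosphate] (5 mol %; enantiomer chosen for the S configuration of 11), 4 Å MS, toluene, 0 °C
Reagents that add atoms: none
Why: Chiral phosphoric acid-catalysed desymmetrising carbonyl–amine condensation of a 2,2-disubstituted cyclobutane-1,3-dione: the catalyst selects one of the two enantiotopic carbonyl groups and thereby turns the prochiral quaternary carbon into a stereocentre; the (S)-enaminone is needed, and the catalyst antipode that leads to it is assigned by a test reaction.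

Step 6
Reactants: 11 (S)-4-methyl-4-(3-methylbut-2-en-1-yl)-3-(phenylamino)cyclobut-2-en-1-one
Product: 13 (R)-3-ethoxy-4-methyl-4-(3-methylbut-2-en-1-yl)cyclobut-2-en-1-one, via O-ethyl iminium tetrafluoroborate 12 (not isolated)
Conditions: Et3OBF4 (1.1 equiv), CH2Cl2, 0 °C → rt; then H2O/THF, 0 °C → rt; aq. NaHCO3
Reagents that add atoms: triethyloxonium tetrafluoroborate, CC[O+](CC)CC.F[B-](F)(F)F; water, O
Why: O-Alkylation of the vinylogous amide gives an alkoxy-iminium ion whose C=N carbon is hydrolysed with loss of aniline (imidate-type hydrolysis), so the two ring carbons exchange roles without passing through the symmetric dione; the stereocentre is untouched and its descriptor changes from S to R only because the ranks of the two ring carbons swap.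

Step 7
Reactants: 14 hexanoyl chloride; 15 N,O-dimethylhydroxylamine hydrochloride
Product: 16 N-methoxy-N-methylhexanamide
Conditions: pyridine (2.2 equiv), CH2Cl2, 0 °C → rt
Reagents that add atoms: none
Why: Amine acylation (Schotten–Baumann type) gives the N-methoxy-N-methylamide needed for a Weinreb ketone synthesis.

Step 8
Reactants: 16 N-methoxy-N-methylhexanamide; 6 ethoxyacetylene
Product: 18 1-ethoxyoct-1-yn-3-one, via lithium ethoxyacetylide 17 (not isolated)
Conditions: 6, n-BuLi, THF, −78 °C; then 16, −78 → −20 °C; AcOH quench
Reagents that add atoms: none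
Why: Weinreb ketone synthesis: the lithium acetylide adds once, the chelated tetrahedral adduct collapses only on quench, and the push–pull ynone is obtained without over-addition.

Step 9
Reactants: 13 (R)-3-ethoxy-4-methyl-4-(3-methylbut-2-en-1-yl)cyclobut-2-en-1-one; 18 1-ethoxyoct-1-yn-3-one
Product: 21 (R)-3,5-diethoxy-2-hexanoyl-4-methyl-4-(3-methylbut-2-en-1-yl)cyclohexa-2,5-dien-1-one, via nickelacyclopentenone 19 (not isolated), via nickelacycloheptadienone 20 (not isolated)
Conditions: Ni(COD)2 (10 mol %), PPh3 (20 mol %), toluene, 0 °C → rt, slow addition of 18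
Reagents that add atoms: none
Why: Proposed new method: Zerovalent nickel should insert with retention into the strained C1–C4 bond of 13 (acyl carbon to quaternary carbon) to give the divalent nickelacyclopentenone 19, whose nickel-bound C4 is an allyl-type terminus that adds to the ethoxy-bearing, electrophilic carbon of ynone 18 (conjugate carbonickelation, new C3–C4 bond, nickelacycle 20), and C–C reductive elimination then joins the acyl carbon to the hexanoyl-bearing carbon (new C1–C2 bond). The closest known reaction type is the nickel-catalysed [4+2] benzannulation of cyclobutenones with alkynes by cleavage of the same C1–C4 bond, known for cyclobutenones that carry a hydrogen at C4 and therefore end as phenols, together with rhodium-catalysed cut-and-sew carboacylation of cyclobutanones; new are the quaternary migrating carbon, which forbids aromatisation and leaves the 4,4-disubstituted cyclohexa-2,5-dienone, and the heteroatom-polarised alkyne. Ring A is closed as a formal [4+2] (four carbons of the cyclobutenone, two of the alkyne): the last bond forms by reductive elimination from a seven-membered nickelacycle, and the release of cyclobutenone ring strain drives the sequence. No new stereocentre arises: the centre set in step 5 is carried over with retention, because C4 stays bound to nickel on the face vacated by C1 and oxidative addition, migratory insertion and reductive elimination are each stereoretentive. The step needs one alkyne orientation, which matched polarity should secure: in 19 the ring enol ether makes C4 nucleophilic and C1 is an acyl electrophile, while in 18 the ethoxy donor and the ketone acceptor both make the oxygen-bearing alkyne carbon electrophilic and its neighbour enolate-like. It also needs the thermal electrocyclic opening of 13 to a free, achiral vinylketene to stay silent, which a reaction temperature at or below room temperature should secure.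

Step 10
Reactants: 21 (R)-3,5-diethoxy-2-hexanoyl-4-methyl-4-(3-methylbut-2-en-1-yl)cyclohexa-2,5-dien-1-one
Product: 22 (R)-2-hexanoyl-3,5-dihydroxy-4-methyl-4-(3-methylbut-2-en-1-yl)cyclohexa-2,5-dien-1-one
Conditions: 1 M aq. HCl, THF, 40 °C
Reagents that add atoms: water, O
Why: Acid hydrolysis of both vinylogous ethyl esters (water adds to the protonated β-alkoxyenone, ethanol leaves) unveils the enolised β-triketone; the quaternary centre has no α-hydrogen and its two ring flanks stay different (hexanoyl against H), so it cannot racemise.

Step 11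
Reactants: 23 phloroglucinol; 24 butyryl chloride
Product: 25 1-(2,4,6-trihydroxyphenyl)butan-1-one
Conditions: AlCl3 (3.5 equiv), PhNO2/CH2Cl2, 0 → 40 °C; aq. HCl
Reagents that add atoms: none
Why: Friedel–Crafts C-acylation of phloroglucinol; the first acyl group deactivates the ring, so monoacylation should prevail.

Step 12
Reactants: 25 1-(2,4,6-trihydroxyphenyl)butan-1-one
Product: 26 1-(2,6-dihydroxy-4-methoxyphenyl)butan-1-one
Conditions: Me2SO4 (1.0 equiv), K2CO3 (1.0 equiv), acetone, rt
Reagents that add atoms: dimethyl sulfate, COS(=O)(=O)OC
Why: Williamson etherification: the para hydroxyl is the only one not hydrogen-bonded to the ketone, hence the most acidic and nucleophilic, so one equivalent of methylating agent should give the 4-O-methyl ether.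

Step 13
Reactants: 26 1-(2,6-dihydroxy-4-methoxyphenyl)butan-1-one
Product: 27 1-{3-[(dimethylamino)methyl]-2,6-dihydroxy-4-methoxyphenyl}butan-1-one
Conditions: CH2=NMe2+ I− (1.0 equiv), Et3N (1.0 equiv), CH2Cl2, 0 °C → rt
Reagents that add atoms: N,N-dimethylmethyleneiminium iodide, C=[N+](C)C.[I-]
Why: Mannich aminomethylation with the preformed iminium salt at one of the two equivalent ring positions between OH and OMe; one equivalent limits double aminomethylation.

Step 14
Reactants: 22 (R)-2-hexanoyl-3,5-dihydroxy-4-methyl-4-(3-methylbut-2-en-1-yl)cyclohexa-2,5-dien-1-one; 27 1-{3-[(dimethylamino)methyl]-2,6-dihydroxy-4-methoxyphenyl}butan-1-one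
Product: 29 (R)-6-[(3-butanoyl-2,4-dihydroxy-6-methoxyphenyl)methyl]-2-hexanoyl-3,5-dihydroxy-4-methyl-4-(3-methylbut-2-en-1-yl)cyclohexa-2,5-dien-1-one (CNP0219674.1), via ortho-quinone methide 28 (not isolated)
Conditions: 27 (1.2 equiv), 1,4-dioxane, 90 °C
Reagents that add atoms: none
Why: The acidic enol of 22 protonates the benzylic amine, thermal loss of dimethylamine gives the ortho-quinone methide, and C6 of the cyclic β-diketone unit adds to its exocyclic CH2 (Michael addition with rearomatisation of ring B), which forms the methylene bridge without touching the stereocentre.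

**Compound list**
1 | propionic acid | CCC(=O)O | starting material
2 | prenyl bromide (1-bromo-3-methylbut-2-ene) | CC(C)=CCBr | starting material
3 | dilithium enediolate of propionic acid (formed in situ) | CC=C(O[Li])O[Li] | intermediate
4 | 2,5-dimethylhex-4-enoic acid (racemic) | CC(CC=C(C)C)C(=O)O | intermediate
5 | 2,5-dimethylhex-4-enoyl chloride (racemic) | CC(CC=C(C)C)C(=O)Cl | intermediate
6 | ethoxyacetylene | C#COCC | starting material
7 | methyl(prenyl)ketene, 2,5-dimethylhexa-1,4-dien-1-one (formed in situ) | CC(CC=C(C)C)=C=O | intermediate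
8 | rac-3-ethoxy-4-methyl-4-(3-methylbut-2-en-1-yl)cyclobut-2-en-1-one | CCOC1=CC(=O)C1(C)CC=C(C)C | intermediate
9 | 2-methyl-2-(3-methylbut-2-en-1-yl)cyclobutane-1,3-dione (achiral) | CC1(CC=C(C)C)C(=O)CC1=O | intermediate
10 | aniline | Nc1ccccc1 | starting material
11 | (S)-4-methyl-4-(3-methylbut-2-en-1-yl)-3-(phenylamino)cyclobut-2-en-1-one | O=C1C=C(Nc2ccccc2)[C@]1(C)CC=C(C)C | intermediate
12 | (S)-configured O-ethyl N-phenyl cyclobutene iminium tetrafluoroborate (formed in situ) | CCOC1=CC(=[NH+]c2ccccc2)[C@]1(C)CC=C(C)C.F[B-](F)(F)F | intermediate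
13 | (R)-3-ethoxy-4-methyl-4-(3-methylbut-2-en-1-yl)cyclobut-2-en-1-one | CCOC1=CC(=O)[C@]1(C)CC=C(C)C | intermediate
14 | hexanoyl chloride | CCCCCC(=O)Cl | starting material
15 | N,O-dimethylhydroxylamine hydrochloride | CNOC.Cl | starting material
16 | N-methoxy-N-methylhexanamide | CCCCCC(=O)N(C)OC | intermediate
17 | lithium ethoxyacetylide (formed in situ) | [Li]C#COCC | intermediate
18 | 1-ethoxyoct-1-yn-3-one | CCCCCC(=O)C#COCC | intermediate
19 | nickelacyclopentenone from insertion of nickel into C1–C4 of 13 (phosphine ligands omitted; formed in situ) | O=C1C=C(OCC)[C@@](C)(CC=C(C)C)[Ni]1 | intermediate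
20 | nickelacycloheptadienone after insertion of 18 (phosphine ligands omitted; formed in situ) | CCCCCC(=O)C1=C(OCC)[C@](C)(CC=C(C)C)C(OCC)=CC(=O)[Ni]1 | intermediate
21 | (R)-3,5-diethoxy-2-hexanoyl-4-methyl-4-(3-methylbut-2-en-1-yl)cyclohexa-2,5-dien-1-one | CCCCCC(=O)C1=C(OCC)[C@](C)(CC=C(C)C)C(OCC)=CC1=O | intermediate
22 | (R)-2-hexanoyl-3,5-dihydroxy-4-methyl-4-(3-methylbut-2-en-1-yl)cyclohexa-2,5-dien-1-one | CCCCCC(=O)C1=C(O)[C@](C)(CC=C(C)C)C(O)=CC1=O | intermediate
23 | phloroglucinol | Oc1cc(O)cc(O)c1 | starting material
24 | butyryl chloride | CCCC(=O)Cl | starting material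
25 | 1-(2,4,6-trihydroxyphenyl)butan-1-one | CCCC(=O)c1c(O)cc(O)cc1O | intermediate
26 | 1-(2,6-dihydroxy-4-methoxyphenyl)butan-1-one | CCCC(=O)c1c(O)cc(OC)cc1O | intermediate
27 | 1-{3-[(dimethylamino)methyl]-2,6-dihydroxy-4-methoxyphenyl}butan-1-one | CCCC(=O)c1c(O)cc(OC)c(CN(C)C)c1O | intermediate
28 | ortho-quinone methide of ring B, 2-butanoyl-3-hydroxy-5-methoxy-6-methylenecyclohexa-2,4-dien-1-one (formed in situ) | C=C1C(OC)=CC(O)=C(C(=O)CCC)C1=O | intermediate
29 | (R)-6-[(3-butanoyl-2,4-dihydroxy-6-methoxyphenyl)methyl]-2-hexanoyl-3,5-dihydroxy-4-methyl-4-(3-methylbut-2-en-1-yl)cyclohexa-2,5-dien-1-one | CCCCCC(=O)C1=C(O)[C@](C)(CC=C(C)C)C(O)=C(Cc2c(OC)cc(O)c(C(=O)CCC)c2O)C1=O | target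

**Count and risks**
Total step count: 14. Longest linear sequence: 9 steps (1, 2, 3, 4, 5, 6, 9, 10, 14).

Steps most likely to fail:

1. Step 9 (the step that carries the new-method label). What may go wrong:
   - insertion of the alkyne in the reverse orientation;
   - erosion of enantiomeric purity if nickel leaves the π-face of a vinylketene-type intermediate, or if 13 opens thermally;
   - β-hydride elimination at the nickel-bound quaternary carbon;
   - oligomerisation of the ynone on nickel.

   Fallback, known chemistry only, sets out from 14 (with 2) and comes back at 22. Friedel–Crafts acylation of bought 2,4,6-trihydroxytoluene F1 with 14 (AlCl3, PhNO2) should give 1-(2,4,6-trihydroxy-3-methylphenyl)hexan-1-one F2. Base-mediated dearomatising C-prenylation of F2 with 2 (NaOMe, MeOH, 0 °C) at the methyl-bearing carbon should give racemic 2-hexanoyl-3,5-dihydroxy-4-methyl-4-(3-methylbut-2-en-1-yl)cyclohexa-2,5-dien-1-one F3. Preparative HPLC on a chiral stationary phase then separates 22 from (S)-2-hexanoyl-3,5-dihydroxy-4-methyl-4-(3-methylbut-2-en-1-yl)cyclohexa-2,5-dien-1-one F4, and the route continues with step 14.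

2. Step 6. What may go wrong:
   - alkylation on nitrogen instead of oxygen;
   - attack of water at the ethoxy-bearing carbon, which returns 11;
   - hydrolysis running on to the symmetric dione 9, which costs material.

   Fallback, sets out from 8 and comes back at 13. The racemic cyclobutenone 8 is resolved by preparative supercritical-fluid chromatography on a chiral stationary phase. This gives 13 directly and bypasses steps 4 to 6. The unwanted (S)-3-ethoxy-4-methyl-4-(3-methylbut-2-en-1-yl)cyclobut-2-en-1-one F5 is recycled by hydrolysis to 9.

3. Step 14. What may go wrong: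
   - slow loss of dimethylamine;
   - exchange of the methylene bridge between partners, which leads to symmetric dimers;
   - capture of the quinone methide by a second ring B molecule.

   Fallback, sets out from 22 and 26 and comes back at 29, with the polarity reversed. 22 is aminomethylated at C6 with CH2=NMe2+ I− to give (R)-6-[(dimethylamino)methyl]-2-hexanoyl-3,5-dihydroxy-4-methyl-4-(3-methylbut-2-en-1-yl)cyclohexa-2,5-dien-1-one F6. Warming F6 with 26 expels dimethylamine, and the 6-methylene triketone formed is trapped by the electron-rich free ring carbon of 26 (Friedel–Crafts-type conjugate addition).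

Further compounds
F1 | step 9 | 2,4,6-trihydroxytoluene (bought starting material of the fallback) | Cc1c(O)cc(O)cc1O
F2 | step 9 | 1-(2,4,6-trihydroxy-3-methylphenyl)hexan-1-one | CCCCCC(=O)c1c(O)cc(O)c(C)c1O
F3 | step 9 | rac-2-hexanoyl-3,5-dihydroxy-4-methyl-4-(3-methylbut-2-en-1-yl)cyclohexa-2,5-dien-1-one | CCCCCC(=O)C1=C(O)C(C)(CC=C(C)C)C(O)=CC1=O
F4 | step 9 | (S)-2-hexanoyl-3,5-dihydroxy-4-methyl-4-(3-methylbut-2-en-1-yl)cyclohexa-2,5-dien-1-one | CCCCCC(=O)C1=C(O)[C@@](C)(CC=C(C)C)C(O)=CC1=O
F5 | step 6 | (S)-3-ethoxy-4-methyl-4-(3-methylbut-2-en-1-yl)cyclobut-2-en-1-one | CCOC1=CC(=O)[C@@]1(C)CC=C(C)C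
F6 | step 14 | (R)-6-[(dimethylamino)methyl]-2-hexanoyl-3,5-dihydroxy-4-methyl-4-(3-methylbut-2-en-1-yl)cyclohexa-2,5-dien-1-one | CCCCCC(=O)C1=C(O)[C@](C)(CC=C(C)C)C(O)=C(CN(C)C)C1=O
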